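**Plan**

- Retrosynthesis (pterocarpan numbering throughout): after desilylation, the aryl ether bond O11–C10a of ring C and the B/C ring-fusion bond C6a–C11a are cut together. This leads to a (3R)-3-aryl-2,3-dihydro-5H-1,4-benzodioxepine in which O11 still bridges C6a and C11a, and C10a of ring D carries chlorine.
- Enabling feature: C11a (benzylic to ring A) and C6a (benzylic to the electron-rich ring D) can both sit on the one oxygen O11, and C10a is ortho to the C6a branch. A carbanion at C11a can therefore pull C6a off O11 ([1,2]-Wittig shift, the seven-membered ring contracts to ring B), and the freed O11 alkoxide is placed for five-membered closure onto C10a–Cl (ring C).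
- The dioxepine is cut further at O11–C11a (Williamson), at C6a–O (asymmetric ketone reduction) and at O5–C6 (phenacyl ether), giving a ring A salicylaldehyde and a ring D bromomethyl ketone.
- Forward order: ring A aldehyde (silylation, Stille prenylation); ring D ketone (demethylation, two O-alkylations, tandem Claisen shifts that install the C10 prenyl group and the dimethylpyran ring, silylation/bromination); union, reduction, dioxepine closure; key step closes rings B and C; desilylation.
- Stereochemistry: C6a is set as (R) by CBS reduction, is carried through the Wittig shift with retention, and directs C11a through the ring-constrained collapse; the cis-only closure of ring C filters the ring fusion to (6aR,11aR).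

Key step: step 11

Remark: 5-bromo-2,4-dihydroxybenzaldehyde and 1-(2-chloro-4,5-dimethoxyphenyl)ethanone are taken as catalogue compounds.

Step 1
Reactants: 1 5-bromo-2,4-dihydroxybenzaldehyde
Product: 2 5-bromo-2-hydroxy-4-(triisopropylsilyloxy)benzaldehyde
Conditions: TIPSCl (1.05 equiv), imidazole, CH2Cl2, 0 °C
Reagents that add atoms: triisopropylsilyl chloride, CC(C)[Si](Cl)(C(C)C)C(C)C
Why: Regioselective O-silylation: the 2-OH is locked in a hydrogen bond to the formyl group and is the weaker nucleophile, so the silyl chloride should take the 4-OH only.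

Step 2
Reactants: 2 5-bromo-2-hydroxy-4-(triisopropylsilyloxy)benzaldehyde
Product: 3 2-hydroxy-5-(3-methylbut-2-enyl)-4-(triisopropylsilyloxy)benzaldehyde
Conditions: tributyl(3-methylbut-2-enyl)stannane (1.3 equiv), Pd(PPh3)4 (5 mol %), DMF, 90 °C
Reagents that add atoms: tributyl(3-methylbut-2-enyl)stannane, CCCC[Sn](CCCC)(CCCC)CC=C(C)C
Why: Stille coupling of the aryl bromide with the prenylstannane should deliver the linear prenyl group under neutral conditions that leave the aryl silyl ether, the free phenol and the aldehyde alone.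

Step 3
Reactants: 4 1-(2-chloro-4,5-dimethoxyphenyl)ethanone
Product: 5 1-(2-chloro-4,5-dihydroxyphenyl)ethanone
Conditions: BBr3 (3 equiv), CH2Cl2, −78 °C to rt, then H2O
Reagents that add atoms: none
Why: Lewis acid cleavage of both aryl methyl ethers (BBr3 demethylation) is done before any alkene is present, and the aryl chloride and the acetyl group are inert to it.

Step 4
Reactants: 5 1-(2-chloro-4,5-dihydroxyphenyl)ethanone
Product: 6 1-[2-chloro-5-hydroxy-4-(2-methylbut-3-en-2-yloxy)phenyl]ethanone
Conditions: tert-butyl 2-methylbut-3-en-2-yl carbonate (1.05 equiv), Pd(PPh3)4 (2 mol %), THF, 0 °C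
Reagents that add atoms: tert-butyl 2-methylbut-3-en-2-yl carbonate, CC(C)(C)OC(=O)OC(C)(C)C=C
Why: Tsuji–Trost O-allylation: the tert-butoxide released on ionisation deprotonates the more acidic 4-OH (para to the acetyl group), and this phenoxide should attack the 1,1-dimethylallyl–palladium cation at its substituted terminus at low temperature to give the tertiary monoether.

Step 5
Reactants: 6 1-[2-chloro-5-hydroxy-4-(2-methylbut-3-en-2-yloxy)phenyl]ethanone
Product: 7 1-[2-chloro-4-(2-methylbut-3-en-2-yloxy)-5-(2-methylbut-3-yn-2-yloxy)phenyl]ethanone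
Conditions: 3-chloro-3-methylbut-1-yne (1.5 equiv), DBU, CuCl2 (1 mol %), MeCN, 0 °C
Reagents that add atoms: 3-chloro-3-methylbut-1-yne, CC(C)(Cl)C#C
Why: Copper-catalysed propargylic etherification of the remaining phenol by the tertiary propargyl chloride, the standard way to 1,1-dimethylpropargyl aryl ethers, should proceed at 0 °C without disturbing the allyl ether.

Step 6
Reactants: 7 1-[2-chloro-4-(2-methylbut-3-en-2-yloxy)-5-(2-methylbut-3-yn-2-yloxy)phenyl]ethanone
Product: 9 1-[6-chloro-8-hydroxy-2,2-dimethyl-7-(3-methylbut-2-enyl)-2H-chromen-5-yl]ethanone, via prenylphenol propargyl ether 8 (not isolated)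
Conditions: o-xylene, 145 °C
Reagents that add atoms: none
Why: Two aromatic Claisen rearrangements in one heating: the 1,1-dimethylallyl ether shifts to its only free ortho carbon with allyl inversion to give the linear prenyl group of 8, and the propargyl ether shifts to its only free ortho carbon and continues by enolisation, 1,5-hydrogen shift and oxa-6π electrocyclisation to the 2,2-dimethyl-2H-chromene.

Step 7
Reactants: 9 1-[6-chloro-8-hydroxy-2,2-dimethyl-7-(3-methylbut-2-enyl)-2H-chromen-5-yl]ethanone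
Product: 11 2-bromo-1-[6-chloro-2,2-dimethyl-7-(3-methylbut-2-enyl)-8-(triisopropylsilyloxy)-2H-chromen-5-yl]ethanone, via bis-silyl enol ether 10 (not isolated)
Conditions: TIPSOTf (2.3 equiv), Et3N, CH2Cl2, 0 °C to rt; crude 10 then NBS (1.0 equiv), THF, −78 °C
Reagents that add atoms: triisopropylsilyl triflate, CC(C)[Si](OS(=O)(=O)C(F)(F)F)(C(C)C)C(C)C; N-bromosuccinimide, O=C1CCC(=O)N1Br
Why: Silyl triflate and amine should silylate the hindered phenol and turn the methyl ketone into its silyl enol ether, which is far more nucleophilic than the prenyl and chromene double bonds and is therefore brominated selectively by NBS (α-bromination of a ketone through its enol silane).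

Step 8
Reactants: 3 2-hydroxy-5-(3-methylbut-2-enyl)-4-(triisopropylsilyloxy)benzaldehyde; 11 2-bromo-1-[6-chloro-2,2-dimethyl-7-(3-methylbut-2-enyl)-8-(triisopropylsilyloxy)-2H-chromen-5-yl]ethanone
Product: 12 2-{2-[6-chloro-2,2-dimethyl-7-(3-methylbut-2-enyl)-8-(triisopropylsilyloxy)-2H-chromen-5-yl]-2-oxoethoxy}-5-(3-methylbut-2-enyl)-4-(triisopropylsilyloxy)benzaldehyde
Conditions: K2CO3 (1.5 equiv), acetone, rt
Reagents that add atoms: none
Why: Williamson etherification of the phenacyl bromide by the salicylaldehyde phenoxide, kept at room temperature so that the ether does not go on to the aroylbenzofuran (Rap–Stoermer condensation).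

Step 9
Reactants: 12 2-{2-[6-chloro-2,2-dimethyl-7-(3-methylbut-2-enyl)-8-(triisopropylsilyloxy)-2H-chromen-5-yl]-2-oxoethoxy}-5-(3-methylbut-2-enyl)-4-(triisopropylsilyloxy)benzaldehyde
Product: 13 (1R)-1-[6-chloro-2,2-dimethyl-7-(3-methylbut-2-enyl)-8-(triisopropylsilyloxy)-2H-chromen-5-yl]-2-[2-(hydroxymethyl)-4-(3-methylbut-2-enyl)-5-(triisopropylsilyloxy)phenoxy]ethanol
Conditions: (R)-2-methyl-CBS-oxazaborolidine (0.2 equiv), catecholborane (3 equiv), toluene, −78 to −40 °C; then aq. NaOH
Reagents that add atoms: none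
Why: Corey–Bakshi–Shibata reduction: the di-ortho-substituted aryl group acts as the large and the aryloxymethyl group as the small substituent, so the (R)-catalyst should deliver hydride to the face that gives the (R)-carbinol (the future C6a), while the aldehyde is reduced to the benzylic alcohol in the same operation and catecholborane leaves the trisubstituted alkenes alone.

Step 10
Reactants: 13 (1R)-1-[6-chloro-2,2-dimethyl-7-(3-methylbut-2-enyl)-8-(triisopropylsilyloxy)-2H-chromen-5-yl]-2-[2-(hydroxymethyl)-4-(3-methylbut-2-enyl)-5-(triisopropylsilyloxy)phenoxy]ethanol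
Product: 15 (3R)-3-[6-chloro-2,2-dimethyl-7-(3-methylbut-2-enyl)-8-(triisopropylsilyloxy)-2H-chromen-5-yl]-7-(3-methylbut-2-enyl)-8-(triisopropylsilyloxy)-2,3-dihydro-5H-1,4-benzodioxepine, via benzylic tosylate alkoxide 14 (not isolated)
Conditions: NaH (2.2 equiv), 1-(p-toluenesulfonyl)imidazole (1.05 equiv), THF (0.01 M), 0 °C to rt
Reagents that add atoms: none
Why: One-pot cyclodehydration of a diol (intramolecular Williamson etherification): the unhindered primary benzylic alkoxide is sulfonylated and the secondary alkoxide displaces the electron-rich benzylic tosylate in a 7-exo-tet closure, so the C6a–O bond is never broken and the (R) configuration is kept.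

Step 11
Reactants: 15 (3R)-3-[6-chloro-2,2-dimethyl-7-(3-methylbut-2-enyl)-8-(triisopropylsilyloxy)-2H-chromen-5-yl]-7-(3-methylbut-2-enyl)-8-(triisopropylsilyloxy)-2,3-dihydro-5H-1,4-benzodioxepine
Product: 18 (6aR,11aR)-3,9-bis-O-(triisopropylsilyl)lespecyrtin E3, via C11a-lithiated dioxepine 16 (not isolated), via lithium cis-isoflavan-4-olate 17 (not isolated)
Conditions: s-BuLi (1.1 equiv), THF, −78 °C, then −20 °C; then Pd2(dba)3 (2.5 mol %), t-BuXPhos (6 mol %), toluene, 80 °C
Reagents that add atoms: none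
Why: Proposed new method: s-BuLi removes one C11a–H, the only proton that is benzylic, α to oxygen and held between the two chelating ether oxygens O5 and O11, and the lithio ether 16 undergoes a [1,2]-Wittig shift in which the weak secondary benzylic O11–C6a bond breaks to a tethered ketyl/benzyl radical pair that recombines at carbon, so the seven-membered dioxepine contracts to the six-membered ring B (1,2-migration, ring contraction) and O11 is released as the lithium alkoxide 17. The closest known reaction types are the [1,2]-Wittig rearrangement of benzyl ethers for this stage and the Buchwald–Hartwig-type palladium-catalysed intramolecular etherification of aryl halides by secondary alkoxides for the next, which are here joined in one flask without isolating the alcohol. C6a should keep its (R) configuration because the migrating carbon is delivered with retention within a pair that cannot diffuse apart, and C11a is set by least-motion collapse onto the ketyl face that C6a already overhangs in the chair-like dioxepine with ring D equatorial, which is expected to put O11 and ring D cis (3R,4R). Zerovalent palladium then inserts into the C10a–Cl bond, the alkoxide binds and C–O reductive elimination closes the five-membered ring C (5-exo closure onto C10a through a six-membered palladacycle); this closure is open only to the cis-olate, so the cis-(6aR,11aR) ring fusion should result and any trans-olate should remain as a separable alcohol. The step needs lithiation at C11a in preference to the two prenyl CH2 groups, C4–H of ring A and C6a–H, which the double oxygen chelation and the bulky silyl ethers should secure, and it needs an aryl halide that survives s-BuLi, which is why C10a carries chlorine between two substituents (no halogen–lithium exchange at −78 °C, no ortho hydrogen for aryne formation).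

Step 12
Reactants: 18 (6aR,11aR)-3,9-bis-O-(triisopropylsilyl)lespecyrtin E3
Product: 19 lespecyrtin E3
Conditions: TBAF (2.5 equiv), THF, 0 °C; then aq. NH4Cl
Reagents that add atoms: none
Why: Fluoride-induced cleavage of both aryl silyl ethers (desilylation) under non-acidic conditions should spare the prenyl groups, the chromene and the acid-labile benzylic C11a–O11 bond, and it leaves both stereocentres untouched.

**Compound list**

1 | 5-bromo-2,4-dihydroxybenzaldehyde | O=Cc1cc(Br)c(O)cc1O | starting material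
2 | 5-bromo-2-hydroxy-4-(triisopropylsilyloxy)benzaldehyde | O=Cc1cc(Br)c(O[Si](C(C)C)(C(C)C)C(C)C)cc1O | intermediate
3 | 2-hydroxy-5-(3-methylbut-2-enyl)-4-(triisopropylsilyloxy)benzaldehyde | O=Cc1cc(CC=C(C)C)c(O[Si](C(C)C)(C(C)C)C(C)C)cc1O | intermediate
4 | 1-(2-chloro-4,5-dimethoxyphenyl)ethanone | CC(=O)c1cc(OC)c(OC)cc1Cl | starting material
5 | 1-(2-chloro-4,5-dihydroxyphenyl)ethanone | CC(=O)c1cc(O)c(O)cc1Cl | intermediate
6 | 1-[2-chloro-5-hydroxy-4-(2-methylbut-3-en-2-yloxy)phenyl]ethanone | CC(=O)c1cc(O)c(OC(C)(C)C=C)cc1Cl | intermediate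
7 | 1-[2-chloro-4-(2-methylbut-3-en-2-yloxy)-5-(2-methylbut-3-yn-2-yloxy)phenyl]ethanone | CC(=O)c1cc(OC(C)(C)C#C)c(OC(C)(C)C=C)cc1Cl | intermediate
8 | 1-[2-chloro-4-hydroxy-3-(3-methylbut-2-enyl)-5-(2-methylbut-3-yn-2-yloxy)phenyl]ethanone | CC(=O)c1cc(OC(C)(C)C#C)c(O)c(CC=C(C)C)c1Cl | intermediate
9 | 1-[6-chloro-8-hydroxy-2,2-dimethyl-7-(3-methylbut-2-enyl)-2H-chromen-5-yl]ethanone | CC(=O)c1c(Cl)c(CC=C(C)C)c(O)c2OC(C)(C)C=Cc12 | intermediate
10 | 6-chloro-2,2-dimethyl-7-(3-methylbut-2-enyl)-8-(triisopropylsilyloxy)-5-[1-(triisopropylsilyloxy)ethenyl]-2H-chromene | C=C(O[Si](C(C)C)(C(C)C)C(C)C)c1c(Cl)c(CC=C(C)C)c(O[Si](C(C)C)(C(C)C)C(C)C)c2OC(C)(C)C=Cc12 | intermediate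
11 | 2-bromo-1-[6-chloro-2,2-dimethyl-7-(3-methylbut-2-enyl)-8-(triisopropylsilyloxy)-2H-chromen-5-yl]ethanone | BrCC(=O)c1c(Cl)c(CC=C(C)C)c(O[Si](C(C)C)(C(C)C)C(C)C)c2OC(C)(C)C=Cc12 | intermediate
12 | 2-{2-[6-chloro-2,2-dimethyl-7-(3-methylbut-2-enyl)-8-(triisopropylsilyloxy)-2H-chromen-5-yl]-2-oxoethoxy}-5-(3-methylbut-2-enyl)-4-(triisopropylsilyloxy)benzaldehyde | O=Cc1cc(CC=C(C)C)c(O[Si](C(C)C)(C(C)C)C(C)C)cc1OCC(=O)c1c(Cl)c(CC=C(C)C)c(O[Si](C(C)C)(C(C)C)C(C)C)c2OC(C)(C)C=Cc12 | intermediate
13 | (1R)-1-[6-chloro-2,2-dimethyl-7-(3-methylbut-2-enyl)-8-(triisopropylsilyloxy)-2H-chromen-5-yl]-2-[2-(hydroxymethyl)-4-(3-methylbut-2-enyl)-5-(triisopropylsilyloxy)phenoxy]ethanol | OCc1cc(CC=C(C)C)c(O[Si](C(C)C)(C(C)C)C(C)C)cc1OC[C@H](O)c1c(Cl)c(CC=C(C)C)c(O[Si](C(C)C)(C(C)C)C(C)C)c2OC(C)(C)C=Cc12 | intermediate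
14 | sodium (1R)-1-[6-chloro-2,2-dimethyl-7-(3-methylbut-2-enyl)-8-(triisopropylsilyloxy)-2H-chromen-5-yl]-2-[4-(3-methylbut-2-enyl)-2-(p-toluenesulfonyloxymethyl)-5-(triisopropylsilyloxy)phenoxy]ethanolate | [Na+].[O-][C@@H](COc1cc(O[Si](C(C)C)(C(C)C)C(C)C)c(CC=C(C)C)cc1COS(=O)(=O)c1ccc(C)cc1)c1c(Cl)c(CC=C(C)C)c(O[Si](C(C)C)(C(C)C)C(C)C)c2OC(C)(C)C=Cc12 | intermediate
15 | (3R)-3-[6-chloro-2,2-dimethyl-7-(3-methylbut-2-enyl)-8-(triisopropylsilyloxy)-2H-chromen-5-yl]-7-(3-methylbut-2-enyl)-8-(triisopropylsilyloxy)-2,3-dihydro-5H-1,4-benzodioxepine | CC(C)=CCc1cc2CO[C@@H](COc2cc1O[Si](C(C)C)(C(C)C)C(C)C)c1c(Cl)c(CC=C(C)C)c(O[Si](C(C)C)(C(C)C)C(C)C)c2OC(C)(C)C=Cc12 | intermediate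
16 | (3R)-5-lithio derivative of 15 (lithium at the benzylic C5 of the dioxepine, the future C11a) | CC(C)=CCc1cc2C([Li])O[C@@H](COc2cc1O[Si](C(C)C)(C(C)C)C(C)C)c1c(Cl)c(CC=C(C)C)c(O[Si](C(C)C)(C(C)C)C(C)C)c2OC(C)(C)C=Cc12 | intermediate
17 | lithium (3R,4R)-3-[6-chloro-2,2-dimethyl-7-(3-methylbut-2-enyl)-8-(triisopropylsilyloxy)-2H-chromen-5-yl]-6-(3-methylbut-2-enyl)-7-(triisopropylsilyloxy)chroman-4-olate | [Li+].CC(C)=CCc1cc2c(cc1O[Si](C(C)C)(C(C)C)C(C)C)OC[C@H]([C@H]2[O-])c1c(Cl)c(CC=C(C)C)c(O[Si](C(C)C)(C(C)C)C(C)C)c2OC(C)(C)C=Cc12 | intermediate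
18 | (6aR,11aR)-3,9-bis-O-(triisopropylsilyl)lespecyrtin E3 | CC(C)=CCc1cc2c(cc1O[Si](C(C)C)(C(C)C)C(C)C)OC[C@H]1c3c4c(c(O[Si](C(C)C)(C(C)C)C(C)C)c(CC=C(C)C)c3O[C@@H]21)OC(C)(C)C=C4 | intermediate
19 | lespecyrtin E3, (6aR,11aR) | CC(C)=CCc1cc2c(cc1O)OC[C@H]1c3c4c(c(O)c(CC=C(C)C)c3O[C@@H]21)OC(C)(C)C=C4 | target

**Step count and risks**

Total step count: 12. Longest linear sequence: 10 steps (steps 3 to 7, then 8 to 12).

Steps most likely to fail:

Step 11 (key step, proposed new method). The radical pair may recombine with loss of configuration at C6a or on the other ketyl face, and the palladium cycle may stall on the hindered aryl chloride in the presence of lithium salts. The fallback uses known chemistry and sets the stereochemistry by a catalyst instead of by chirality transfer. Setting out from 15, the Wittig ring contraction alone (s-BuLi, THF, −78 to −20 °C, NH4Cl quench) would give the C4-epimeric 3-aryl-chroman-4-ols F1. Oxidation with Dess–Martin periodinane would give the 3-aryl-chroman-4-one F2, whose C3 is enolisable. Asymmetric transfer hydrogenation with dynamic kinetic resolution, RuCl(p-cymene)[(R,R)-TsDPEN] in HCO2H/Et3N, would give the cis-(3R,4R)-3-aryl-chroman-4-ol F3. A separate etherification with Pd2(dba)3/t-BuXPhos and NaOt-Bu in toluene at 80 °C would rejoin the route at 18.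

Step 9. Facial selectivity may be poor, because the di-ortho-substituted aryl group is twisted out of the carbonyl plane and may no longer differ enough from the aryloxymethyl group, and hydroboration of the alkenes may compete. The fallback builds the carbinol by epoxide opening instead of ketone reduction. Setting out from 11 and 3, NaBH4 (MeOH, 0 °C) would give the racemic 2-bromo-1-arylethanol F4, and K2CO3 would close it to the racemic aryl oxirane F5. Kinetic resolution by ring opening at the CH2 terminus with phenol 3 (0.45 equiv), catalysed by (S,S)-Co(salen)(OAc) (the enantiomer expected to open the (R)-epoxide), would give the (R)-hydroxy aldehyde F6. NaBH4 reduction of its formyl group would rejoin the route at 13.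

Step 6. The tertiary allyl group may be lost thermally before it rearranges, or the free phenol may decompose at 145 °C before both shifts are complete. The fallback separates the two events and replaces the thermal propargyl shift by metal catalysis. Setting out from 7, the allyl shift alone would be run with Eu(fod)3 (10 mol %) in CHCl3 at 50 °C and the prenylphenol 8 isolated. Silylation (TIPSOTf, 2,6-lutidine) would give the silyl ether F7. Ph3PAuNTf2 (2 mol %) in CH2Cl2 at rt would close the pyran ring by 6-endo hydroarylation of the alkyne, giving the silylated chromenyl methyl ketone F8. TIPSOTf/Et3N would then convert F8 into the silyl enol ether 10, where the fallback rejoins the route.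

Further compounds
F1 | step 11 | 3-[6-chloro-2,2-dimethyl-7-(3-methylbut-2-enyl)-8-(triisopropylsilyloxy)-2H-chromen-5-yl]-6-(3-methylbut-2-enyl)-7-(triisopropylsilyloxy)chroman-4-ol (C4 epimers) | CC(C)=CCc1cc2c(cc1O[Si](C(C)C)(C(C)C)C(C)C)OCC(C2O)c1c(Cl)c(CC=C(C)C)c(O[Si](C(C)C)(C(C)C)C(C)C)c2OC(C)(C)C=Cc12
F2 | step 11 | 3-[6-chloro-2,2-dimethyl-7-(3-methylbut-2-enyl)-8-(triisopropylsilyloxy)-2H-chromen-5-yl]-6-(3-methylbut-2-enyl)-7-(triisopropylsilyloxy)chroman-4-one | CC(C)=CCc1cc2c(cc1O[Si](C(C)C)(C(C)C)C(C)C)OCC(C2=O)c1c(Cl)c(CC=C(C)C)c(O[Si](C(C)C)(C(C)C)C(C)C)c2OC(C)(C)C=Cc12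
F3 | step 11 | (3R,4R)-3-[6-chloro-2,2-dimethyl-7-(3-methylbut-2-enyl)-8-(triisopropylsilyloxy)-2H-chromen-5-yl]-6-(3-methylbut-2-enyl)-7-(triisopropylsilyloxy)chroman-4-ol | CC(C)=CCc1cc2c(cc1O[Si](C(C)C)(C(C)C)C(C)C)OC[C@H]([C@H]2O)c1c(Cl)c(CC=C(C)C)c(O[Si](C(C)C)(C(C)C)C(C)C)c2OC(C)(C)C=Cc12
F4 | step 9 | racemic 2-bromo-1-[6-chloro-2,2-dimethyl-7-(3-methylbut-2-enyl)-8-(triisopropylsilyloxy)-2H-chromen-5-yl]ethanol | OC(CBr)c1c(Cl)c(CC=C(C)C)c(O[Si](C(C)C)(C(C)C)C(C)C)c2OC(C)(C)C=Cc12
F5 | step 9 | racemic 2-[6-chloro-2,2-dimethyl-7-(3-methylbut-2-enyl)-8-(triisopropylsilyloxy)-2H-chromen-5-yl]oxirane | C1OC1c1c(Cl)c(CC=C(C)C)c(O[Si](C(C)C)(C(C)C)C(C)C)c2OC(C)(C)C=Cc12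
F6 | step 9 | 2-{(2R)-2-[6-chloro-2,2-dimethyl-7-(3-methylbut-2-enyl)-8-(triisopropylsilyloxy)-2H-chromen-5-yl]-2-hydroxyethoxy}-5-(3-methylbut-2-enyl)-4-(triisopropylsilyloxy)benzaldehyde | O=Cc1cc(CC=C(C)C)c(O[Si](C(C)C)(C(C)C)C(C)C)cc1OC[C@H](O)c1c(Cl)c(CC=C(C)C)c(O[Si](C(C)C)(C(C)C)C(C)C)c2OC(C)(C)C=Cc12
F7 | step 6 | 1-[2-chloro-3-(3-methylbut-2-enyl)-5-(2-methylbut-3-yn-2-yloxy)-4-(triisopropylsilyloxy)phenyl]ethanone | CC(=O)c1cc(OC(C)(C)C#C)c(O[Si](C(C)C)(C(C)C)C(C)C)c(CC=C(C)C)c1Cl
F8 | step 6 | 1-[6-chloro-2,2-dimethyl-7-(3-methylbut-2-enyl)-8-(triisopropylsilyloxy)-2H-chromen-5-yl]ethanone | CC(=O)c1c(Cl)c(CC=C(C)C)c(O[Si](C(C)C)(C(C)C)C(C)C)c2OC(C)(C)C=Cc12
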